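The rise of Z from 2.00 min to 5.00 min, in percent of the G charged, was 1.46 times larger in Saturday's run than in Tuesday's, and Tuesday's charge of G was 1.47 times Saturday's.

| setting | Saturday's | Tuesday's | south-west | north-east |
|---|---|---|---|---|
| G | 0.15 M | 0.22 M | 0.30 M | 0.30 M |
| L | 130 mM (held) | 130 mM (held) | 130 mM (held) | 130 mM (held) |
| remark | run made earlier | run made earlier |  |  |
| time |  |  | 8.0 min | 12 min |

| run | time / min | Z / % | E / % | G / % | Q / % | X / % |
|---|---|---|---|---|---|---|
| Saturday's | 1.00 | 4.1 | 77.3 | 9.3 | 4.3 | 0 |
| Saturday's | 2.00 | 12.7 | 81.5 | 1.3 | 4.1 | 0 |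
| Saturday's | 3.00 | 20.7 | 75.1 | 1.0 | 3.9 | 0 |
| Saturday's | 4.00 | 28.4 | 68.3 | 0 | 3.7 | 0 |
| Saturday's | 5.00 | 36.2 | 61.0 | 0.4 | 4.7 | 0 |
| Tuesday's | 0.417 | 2.2 | 53.3 | 43.3 | 4.2 | 0 |
| Tuesday's | 1.33 | 5.2 | 83.0 | 5.7 | 4.0 | 0 |
| Tuesday's | 2.00 | 9.7 | 84.3 | 0.8 | 4.0 | 0.9 |
| Tuesday's | 3.00 | 14.8 | 80.3 | 0 | 4.9 | 0 |
| Tuesday's | 5.00 | 25.8 | 71.5 | 1.0 | 3.6 | 0.5 |

(scatter of a reading: 1 percentage point)

- which of these there is most of at the end, counted by the G in it, south-west (X / E / Q / Z)
- which of these there is most of at the end, counted by the G in it, north-east (X / E / Q / Z)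
- final amount of the leader among these, as a percentage of the G charged, in south-west
- final amount of the leader among these, as a percentage of the G charged, in north-east

- a species is counted by the G in it: one X counts as two
- the earlier runs were read with a standard deviation of 1 percentage point
- at the start none of L is in solution

1. G clears early: in Saturday's run at 2.00 min, G reads 1.3%, E 81.5%, Q 4.1% and X 0%. After that, E falls as Z rises in both runs.

2. Matching ratios mean the same concentration of Z appears per minute at either charge. Saturday's run gives 11.8 mM/min and Tuesday's 11.8 mM/min. Their mean is the supply rate, the concentration of Z formed per minute at these two charges of G, 11.8 mM/min. Read so, the rise is zero-order, and this reckoning takes it as a rate-limiting step: L enters solution steadily and E takes it up.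

3. A constant rate integrates to a straight line: Z equals the supply rate times the time after a lag. The readings at 5.00 min put that lag at 0.285 min.

4. Dividing by the charge gives Z as a share. South-west reaches 30.3% and north-east 46.0%. With Q near 4.0%, E stands at 65.7% and 50.0%. North-east's Z then comes to 138 mM, more than 130 mM, but that figure is a held saturation concentration, so this reckoning lets the line run past it.

5. The forecast names E in south-west and E in north-east, at 66% and 53%, reading the rise as “zero-order and independent of E”. At north-east its figure stands above this reckoning's 50.0%.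

The flasks give E 65.2% and Z 30.8% in south-west, and E 51.1% and Z 45.5% in north-east.

    G → E (k = 2.00 /min)
    G ⇌ Q (K = 3.20, k = 0.100 /min)
    J + E ⇌ Z (K = 120 /M, k = 24.0 /M/min)
    L ⇌ J, rate k4*(csat - [J]) (kL = 0.0980 /min)
    G + Q → X (k = 0.140 /M/min)

North-east is not at rest at 12 min: E is made more slowly than it is used up, the net ratio being 0.0287. Its remaining E equals 13.0 min of uptake at the supply rate. The same line gives 18.5% Z for north-east at 5.0 min, where the flask holds 19.3%. Later the line fails: at 30 min, past that clock, E still stands at 11.9%, with J at 0.0629 M. At ten times the time, 120 min, north-east holds E 6.02%, Z 93.7% and J 0.130 M.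

The runs come from a simulation with constants of no real substance, and the scatter is random.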